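The route rests on disconnecting the C1′–C7a′ bond of the bridging γ-lactone. In the target this lactone carbonyl sits on the quaternary carbon C7a′ and is tied through O2′ to C3′, cis-1,3 across the central cyclopentane (C6, C7, C7a′, C3a′, C3′), with C7a′ next to C7′ of ring C. A methyl carbonate on the C3′ oxygen is therefore made to acylate the C7a′ enolate of a C7′ ketone: one operation forms the C–C bond, closes the lactone and fixes the quaternary centre. The precursor is an all-cis hydrofluorene, built by arene hydrogenation of a fluorenone, carrying the C7′ ketone, the C3′ carbonate, a C8′ PMB ether and ring A as a β-methoxy enoate.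

Key step: step 16

Numbering: phthalide numbering; unprimed = butylidenephthalide half (ring A = C3a, C4, C5, C6, C7, C7a), primed = butanoyl half (ring C = C3a′, C4′, C5′, C6′, C7′, C7a′). The "H-face" is the face of the central ring that carries H6, H7 and H3a′.

Assumption: centres that are oxidised later (C3a, C7a, C3′ and C7′ after hydrogenation; C8′ after dihydroxylation, which follows the alkene geometry) are drawn as one isomer because their configuration has no bearing on the target; compounds 9–11 are racemic with one enantiomer drawn.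

Step 1
Reactants: 1 methyl 2,6-dihydroxybenzoate
Product: 2 methyl 2-hydroxy-6-(trifluoromethylsulfonyloxy)benzoate
Conditions: Tf2O (1.05 equiv), pyridine, CH2Cl2, −78 → 0 °C
Reagents that add atoms: trifluoromethanesulfonic anhydride, O=S(=O)(OS(=O)(=O)C(F)(F)F)C(F)(F)F
Why: Phenol O-sulfonylation; after the first triflation the remaining chelated hydroxyl sits on a more electron-poor ring and reacts much more slowly, so one equivalent of anhydride should stop at the monotriflate.

Step 2
Reactants: 2 methyl 2-hydroxy-6-(trifluoromethylsulfonyloxy)benzoate; 3 2-(methoxymethoxy)phenylboronic acid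
Product: 4 methyl 2-hydroxy-6-[2-(methoxymethoxy)phenyl]benzoate
Conditions: Pd(PPh3)4 (5 mol %), K2CO3, DME/H2O, 85 °C
Reagents that add atoms: none
Why: Suzuki–Miyaura coupling of an electron-poor aryl triflate forms the C7–C7a′ bond and tolerates the free chelated phenol, while the acetal on the ring C oxygen prevents lactonisation onto the neighbouring ester.

Step 3
Reactants: 4 methyl 2-hydroxy-6-[2-(methoxymethoxy)phenyl]benzoate
Product: 5 methyl 6-hydroxy-3-iodo-2-[2-(methoxymethoxy)phenyl]benzoate
Conditions: NaI, NaOH, NaOCl (aq), MeOH, 0 °C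
Reagents that add atoms: sodium iodide, [Na+].[I-]
Why: Electrophilic aromatic iodination by hypoiodite made in situ attacks only the phenoxide ring, para to the oxygen as is usual for salicylates, which is the future C6, the aryl ether ring being inert in base.

Step 4
Reactants: 5 methyl 6-hydroxy-3-iodo-2-[2-(methoxymethoxy)phenyl]benzoate
Product: 6 methyl 3-hydroxy-5-(methoxymethoxy)-9-oxofluorene-4-carboxylate
Conditions: Pd(PCy3)2 (5 mol %), cesium pivalate (2 equiv), CO (1 atm), DMF, 110 °C
Reagents that add atoms: carbon monoxide, [C-]#[O+]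
Why: Palladium-catalysed cyclocarbonylation of an ortho-iodobiaryl (oxidative addition, CO insertion, carboxylate-assisted C–H palladation at the only free ortho position of ring C, reductive elimination) closes the central five-membered ketone, whose carbon becomes C3′.

Step 5
Reactants: 6 methyl 3-hydroxy-5-(methoxymethoxy)-9-oxofluorene-4-carboxylate
Product: 8 methyl 5-(tert-butyldimethylsilyloxy)-3-hydroxy-9-oxofluorene-4-carboxylate, via fluorenone diphenol 7 (not isolated)
Conditions: HCl (1 M in MeOH), 50 °C; evaporate; TBSCl (1.2 equiv), imidazole, DMF, 0 °C → rt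
Reagents that add atoms: tert-butyldimethylsilyl chloride, CC(C)(C)[Si](C)(C)Cl
Why: Acetal methanolysis frees the ring C phenol and silylation should then occur there only, because the ring A hydroxyl is chelated to the ester and vinylogously acidic, a kind of hydroxyl that resists silyl chlorides; the silyl ether survives hydrogenation and is later removable without acid or base.

Step 6
Reactants: 8 methyl 5-(tert-butyldimethylsilyloxy)-3-hydroxy-9-oxofluorene-4-carboxylate
Product: 9 racemic all-cis perhydrofluorene diol (C3a–OH, C3′–OH, C7′–OTBS, C7a–CO2Me)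
Conditions: H2 (70 bar), Rh/Al2O3 (5 wt % Rh), i-PrOH/EtOAc, 50 °C
Reagents that add atoms: none
Why: Heterogeneous arene hydrogenation over rhodium (the diaryl ketone being reduced to the carbinol on the way) delivers hydrogen from the metal surface, and once the first ring is saturated the bent cis-fused bicycle presents the same convex face of the second arene, so H6, H7, H7a′ and H3a′ (and the hydrogens at C7a, C3a, C7′ and C3′) should all be syn, while rhodium on neutral alumina keeps C–O hydrogenolysis low.

Step 7
Reactants: 9 racemic all-cis perhydrofluorene diol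
Product: 10 racemic all-cis C3′ ketone with ring A as enolised β-keto ester (C7′–OTBS)
Conditions: Dess–Martin periodinane (2.5 equiv), NaHCO3, CH2Cl2, 0 °C → rt
Reagents that add atoms: none
Why: Dess–Martin oxidation of both secondary alcohols under buffered, non-epimerising conditions gives the C3′ ketone and the ring A β-keto ester, drawn as its chelated enol, and thereby erases the carbinol centres at C3a and C3′ and the methine at C7a.

Step 8
Reactants: 10 racemic C3′ ketone with enolised β-keto ester
Product: 11 racemic all-cis C3′ ketone with ring A as β-methoxy enoate (C7′–OTBS)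
Conditions: Me3SiCHN2, MeOH/PhMe, 0 °C → rt
Reagents that add atoms: (trimethylsilyl)diazomethane, C[Si](C)(C)C=[N+]=[N-]
Why: Diazoalkane O-methylation of the acidic chelated enol gives the vinylogous carbonate without base, so that H6 and H3a′ next to the C3′ ketone are not epimerised and ring A has no acidic α-hydrogen left for the later basic steps.

Step 9
Reactants: 11 racemic C3′ ketone with ring A β-methoxy enoate
Product: 12 the same ketone as a single enantiomer (H6, H7, H7a′, H3a′ syn; absolute configuration as in the SMILES)
Conditions: preparative SFC, amylose tris(3,5-dimethylphenylcarbamate) stationary phase, CO2/i-PrOH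
Reagents that add atoms: none
Why: Resolution of the racemate by chromatography on a polysaccharide chiral stationary phase, with no bond change and UV detection through the enoate, should give the enantiomer drawn, whose absolute configuration is to be confirmed by anomalous-dispersion X-ray analysis of a later crystalline intermediate.

Step 10
Reactants: 12 enantiopure C3′ ketone
Product: 13 C3′ butylidene alkene (exocyclic C3′=C8′, propyl drawn syn to C6)
Conditions: n-BuPPh3Br (3 equiv), KN(SiMe3)2 (2.9 equiv), PhMe, 0 °C; then 12, 0 → 80 °C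
Reagents that add atoms: butyltriphenylphosphonium bromide, CCCC[P+](c1ccccc1)(c1ccccc1)c1ccccc1.[Br-]
Why: Wittig olefination of a hindered cyclopentanone with a non-stabilised ylide kept free of excess base, as in the alkylidenation of 17-keto steroids, should give the exocyclic alkene, either geometry of which serves.

Step 11
Reactants: 13 C3′ butylidene alkene
Product: 14 C3′,C8′ diol (tertiary C3′–OH on the H-face)
Conditions: OsO4 (5 mol %), NMO, acetone/H2O, rt
Reagents that add atoms: N-methylmorpholine N-oxide, C[N+]1([O-])CCOCC1; water, O; osmium tetroxide (catalytic oxygen carrier), O=[Os](=O)(=O)=O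
Why: OsO4-catalysed syn-dihydroxylation from the convex H-face of the folded tricycle, the concave face being shielded by C5 and C4′ of rings A and C, sets C3′ with its oxygen on the H-face, while the tetrasubstituted, ester-conjugated ring A alkene is too hindered and electron-poor to react.

Step 12
Reactants: 14 C3′,C8′ diol
Product: 15 C8′ 4-methoxybenzyl ether with free tertiary C3′–OH
Conditions: NaH (1.1 equiv), PMBCl, n-Bu4NI (cat.), DMF, 0 °C → rt
Reagents that add atoms: 4-methoxybenzyl chloride, COc1ccc(CCl)cc1
Why: Williamson etherification in which the secondary C8′ alkoxide is alkylated far faster than the tertiary C3′ one; a benzyl-type ether, unlike a silyl ether, cannot migrate to the neighbouring alkoxide in the next step and can later be removed without acid or base.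

Step 13
Reactants: 15 C8′ PMB ether
Product: 16 C3′ methyl carbonate (C7′–OTBS, C8′–OPMB)
Conditions: LiN(SiMe3)2 (1.2 equiv), THF, −78 °C; ClCO2Me, −78 → 0 °C
Reagents that add atoms: methyl chloroformate, COC(=O)Cl
Why: O-Acylation of the lithium tert-alkoxide by a chloroformate places the future C1′ on the C3′ oxygen as a methyl carbonate, a donor robust enough for the two steps that follow.

Step 14
Reactants: 16 C3′ methyl carbonate
Product: 17 C7′ alcohol (C3′ methyl carbonate, C8′–OPMB)
Conditions: HF·pyridine, pyridine, THF, 0 °C → rt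
Reagents that add atoms: none
Why: Fluoride cleavage of the silyl ether under buffered, weakly acidic conditions leaves the benzyl ether, the carbonate and the enol ether intact and generates no alkoxide that could lactonise onto the nearby ring A ester.

Step 15
Reactants: 17 C7′ alcohol
Product: 18 all-cis tricyclic C7′ ketone with C3′ methyl carbonate, C8′–OPMB and ring A β-methoxy enoate (key-step precursor)
Conditions: Dess–Martin periodinane, NaHCO3, CH2Cl2, 0 °C → rt
Reagents that add atoms: none
Why: Dess–Martin oxidation of the secondary alcohol gives the C7′ ketone under neutral conditions, and the configuration at C7a′ no longer matters because it becomes an enolate carbon in the next step.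

Step 16
Reactants: 18 C7′ ketone with C3′ methyl carbonate
Product: 19 bridged β-keto lactone (C1′ bonded to C7a′ and through O2′ to C3′, lactone on the H-face; C7′ ketone; C8′–OPMB)
Conditions: KOt-Bu (1.2 equiv), THF, −20 → 0 °C; then AcOH
Reagents that add atoms: none
Why: tert-Butoxide equilibrates the ketone between its C6′ and C7a′ enolates, and only the more substituted C7a′ enolate can reach the carbonate carbonyl held on the C3′ oxygen; its α-carbon adds there and methoxide is expelled, the closest known reaction type being the Dieckmann-type intramolecular Claisen C-acylation of a ketone enolate by a carbonate. The γ-lactone closes in a 5-exo-trig mode and gives the 2-oxabicyclo[2.2.1]heptan-3-one unit (C7a′, C1′, O2′, C3′, C3a′) astride the central cyclopentane. The new quaternary stereocentre C7a′ is controlled by the tether: O2′ stands on the H-face of C3′, cis-1,3 to C7a′, so C1′ can only be delivered on that face and ring C stays cis-fused. The step needs regioselectivity (C7a′ over C6′) and C- over O-acylation: the first follows from Curtin–Hammett trapping, the C6′ enolate having no electrophile in five-ring reach, the second from ring size, since O-acylation would need a seven-membered ring. Ring A, a vinylogous carbonate without acidic α-hydrogen, and the etherified C8′ oxygen offer no competing enolate, and low temperature with an acidic quench limits attack of the released methoxide on the non-enolisable β-keto lactone.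

Step 17
Reactants: 19 bridged β-keto lactone
Product: 20 C7′ enol triflate (C6′=C7′–OTf)
Conditions: KN(SiMe3)2, PhNTf2, THF, −78 → −40 °C
Reagents that add atoms: N-phenylbis(trifluoromethanesulfonimide), O=S(=O)(N(c1ccccc1)S(=O)(=O)C(F)(F)F)C(F)(F)F
Why: Enolate O-sulfonylation, in which deprotonation can occur only toward C6′ because C7a′ is quaternary, so a single enol triflate should form.

Step 18
Reactants: 20 C7′ enol triflate
Product: 21 C6′=C7′ alkene (lactone, C8′–OPMB)
Conditions: Pd(OAc)2 (5 mol %), PPh3 (10 mol %), n-Bu3N, HCO2H, DMF, 60 °C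
Reagents that add atoms: none
Why: Palladium-catalysed formate reduction of an enol triflate (oxidative addition to zerovalent palladium, formate exchange, loss of CO2, C–H reductive elimination) replaces the triflate by hydrogen without moving the double bond.

Step 19
Reactants: 21 C6′=C7′ alkene with C8′–OPMB
Product: 22 C8′ alcohol
Conditions: DDQ, CH2Cl2/pH 7 buffer, 0 °C → rt
Reagents that add atoms: none
Why: Oxidative cleavage of the 4-methoxybenzyl ether by DDQ under neutral buffered conditions spares the alkene, the enol ether and the lactone and forms no alkoxide that could shift the lactone acyl group from O2′ to the C8′ oxygen.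

Step 20
Reactants: 22 C8′ alcohol
Product: 23 C8′ ketone (butanoyl group at C3′; ring A β-methoxy enoate)
Conditions: Dess–Martin periodinane, NaHCO3, CH2Cl2, 0 °C → rt
Reagents that add atoms: none
Why: Dess–Martin oxidation of the secondary alcohol to the butanoyl ketone, carried out at once on the crude alcohol so that acyl migration cannot set in.

Step 21
Reactants: 23 butanoyl ketone with ring A β-methoxy enoate
Product: 24 ring A β-keto ester (chelated enol form)
Conditions: 1 M HCl, THF, 40 °C
Reagents that add atoms: water, O
Why: Acid hydrolysis of the vinylogous carbonate (enol ether) to the β-keto ester, conditions under which the bridged lactone, the ketone and the isolated alkene are stable.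

Step 22
Reactants: 24 ring A β-keto ester
Product: 25 ring A enol triflate (C7a=C3a–OTf)
Conditions: Tf2O, i-Pr2NEt, CH2Cl2, −78 °C
Reagents that add atoms: trifluoromethanesulfonic anhydride, O=S(=O)(OS(=O)(=O)C(F)(F)F)C(F)(F)F
Why: O-Triflation of the chelated β-keto ester enol with an amine base at low temperature, under which the far less acidic butanoyl ketone does not enolise.

Step 23
Reactants: 25 ring A enol triflate; 26 1-pentyne
Product: 27 enyne methyl ester (pent-1-ynyl at C3a, CO2Me at C7a)
Conditions: PdCl2(PPh3)2 (5 mol %), CuI (10 mol %), i-Pr2NH, THF, rt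
Reagents that add atoms: none
Why: Sonogashira coupling of the electron-poor vinyl triflate with the terminal alkyne attaches C3 and the future butylidene chain to C3a.

Step 24
Reactants: 27 enyne methyl ester
Product: 28 enynoic acid
Conditions: LiI, EtOAc, reflux; then 1 M HCl
Reagents that add atoms: none
Why: SN2 demethylation of the methyl ester by iodide, a mode of cleavage that cannot open the bridged lactone because its alkyl oxygen sits on the tertiary C3′.

Step 25
Reactants: 28 enynoic acid
Product: 29 CNP0423313.1
Conditions: AgNO3 (10 mol %), acetone, rt, dark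
Reagents that add atoms: none
Why: Silver-catalysed 5-exo-dig lactonisation of the (Z)-2-en-4-ynoic acid, in which anti addition of carboxylate and silver across the alkyne followed by protodemetallation gives the (Z)-butylidene group.

Compound list
1 | methyl 2,6-dihydroxybenzoate | COC(=O)c1c(O)cccc1O | starting material
2 | methyl 2-hydroxy-6-(trifluoromethylsulfonyloxy)benzoate | COC(=O)c1c(O)cccc1OS(=O)(=O)C(F)(F)F | intermediate
3 | 2-(methoxymethoxy)phenylboronic acid | COCOc1ccccc1B(O)O | starting material
4 | methyl 2-hydroxy-6-[2-(methoxymethoxy)phenyl]benzoate | COC(=O)c1c(O)cccc1-c1ccccc1OCOC | intermediate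
5 | methyl 6-hydroxy-3-iodo-2-[2-(methoxymethoxy)phenyl]benzoate | COC(=O)c1c(O)ccc(I)c1-c1ccccc1OCOC | intermediate
6 | methyl 3-hydroxy-5-(methoxymethoxy)-9-oxofluorene-4-carboxylate | COC(=O)c1c(O)ccc2C(=O)c3cccc(OCOC)c3-c12 | intermediate
7 | methyl 3,5-dihydroxy-9-oxofluorene-4-carboxylate (fluorenone diphenol, formed in the flask in step 5) | COC(=O)c1c(O)ccc2C(=O)c3cccc(O)c3-c12 | intermediate
8 | methyl 5-(tert-butyldimethylsilyloxy)-3-hydroxy-9-oxofluorene-4-carboxylate | COC(=O)c1c(O)ccc2C(=O)c3cccc(O[Si](C)(C)C(C)(C)C)c3-c12 | intermediate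
9 | rac-methyl 5-(tert-butyldimethylsilyloxy)-3,9-dihydroxydodecahydrofluorene-4-carboxylate, all-cis (hydrogens at C6, C7, C7a′, C3a′, C7a, C3a, C7′, C3′ all on the H-face; racemate, one enantiomer drawn) | COC(=O)[C@H]2[C@@H](O)CC[C@@H]1[C@H]2[C@@H]2[C@H](O[Si](C)(C)C(C)(C)C)CCC[C@@H]2[C@@H]1O | intermediate
10 | rac-all-cis tricyclic C3′ ketone, ring A as enol of the β-keto ester (C7a=C3a–OH, C7a–CO2Me), C7′–OTBS (racemate, one enantiomer drawn) | COC(=O)C2=C(O)CC[C@@H]1[C@H]2[C@@H]2[C@H](O[Si](C)(C)C(C)(C)C)CCC[C@@H]2C1=O | intermediate
11 | rac-all-cis tricyclic C3′ ketone, ring A as β-methoxy enoate (C7a=C3a–OMe), C7′–OTBS (racemate, one enantiomer drawn) | COC(=O)C2=C(OC)CC[C@@H]1[C@H]2[C@@H]2[C@H](O[Si](C)(C)C(C)(C)C)CCC[C@@H]2C1=O | intermediate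
12 | the ketone of 11 as a single enantiomer (H6, H7, H7a′, H3a′ syn) | COC(=O)C2=C(OC)CC[C@@H]1[C@H]2[C@@H]2[C@H](O[Si](C)(C)C(C)(C)C)CCC[C@@H]2C1=O | intermediate
13 | C3′ butylidene derivative of 12 (exocyclic C3′=C8′, propyl drawn syn to C6) | COC(=O)C2=C(OC)CC[C@@H]1[C@H]2[C@@H]2[C@H](O[Si](C)(C)C(C)(C)C)CCC[C@@H]2/C1=C/CCC | intermediate
14 | C3′,C8′ diol (tertiary C3′–OH on the H-face, 1-hydroxybutyl group on the face of rings A and C) | COC(=O)C2=C(OC)CC[C@@H]1[C@H]2[C@@H]2[C@H](O[Si](C)(C)C(C)(C)C)CCC[C@@H]2[C@@]1([C@@H](O)CCC)O | intermediate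
15 | C8′ 4-methoxybenzyl ether of 14 (free tertiary C3′–OH) | COC(=O)C2=C(OC)CC[C@@H]1[C@H]2[C@@H]2[C@H](O[Si](C)(C)C(C)(C)C)CCC[C@@H]2[C@@]1([C@@H](OCc3ccc(OC)cc3)CCC)O | intermediate
16 | C3′ methyl carbonate of 15 (C7′–OTBS) | COC(=O)C2=C(OC)CC[C@@H]1[C@H]2[C@@H]2[C@H](O[Si](C)(C)C(C)(C)C)CCC[C@@H]2[C@@]1([C@@H](OCc3ccc(OC)cc3)CCC)OC(=O)OC | intermediate
17 | C7′ alcohol (C3′ methyl carbonate, C8′–OPMB) | COC(=O)C2=C(OC)CC[C@@H]1[C@H]2[C@@H]2[C@H](O)CCC[C@@H]2[C@@]1([C@@H](OCc3ccc(OC)cc3)CCC)OC(=O)OC | intermediate
18 | all-cis tricyclic C7′ ketone with C3′ methyl carbonate, C8′–OPMB, ring A β-methoxy enoate (key-step precursor) | COC(=O)C2=C(OC)CC[C@@H]1[C@H]2[C@@H]2C(=O)CCC[C@@H]2[C@@]1([C@@H](OCc3ccc(OC)cc3)CCC)OC(=O)OC | intermediate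
19 | bridged β-keto lactone (C1′ on C7a′ and, through O2′, on C3′; lactone on the H-face; C7′ ketone; C8′–OPMB) | COC(=O)C2=C(OC)CC[C@@H]1[C@H]2[C@]23C(=O)CCC[C@@H]2[C@@]1([C@@H](OCc4ccc(OC)cc4)CCC)OC3=O | intermediate
20 | C7′ enol triflate of 19 (C6′=C7′–OTf) | COC(=O)C2=C(OC)CC[C@@H]1[C@H]2[C@]23C(OS(=O)(=O)C(F)(F)F)=CCC[C@@H]2[C@@]1([C@@H](OCc4ccc(OC)cc4)CCC)OC3=O | intermediate
21 | C6′=C7′ alkene lactone with C8′–OPMB | COC(=O)C2=C(OC)CC[C@@H]1[C@H]2[C@]23C=CCC[C@@H]2[C@@]1([C@@H](OCc4ccc(OC)cc4)CCC)OC3=O | intermediate
22 | C8′ alcohol | COC(=O)C2=C(OC)CC[C@@H]1[C@H]2[C@]23C=CCC[C@@H]2[C@@]1([C@@H](O)CCC)OC3=O | intermediate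
23 | C8′ ketone (butanoyl at C3′), ring A β-methoxy enoate | COC(=O)C2=C(OC)CC[C@@H]1[C@H]2[C@]23C=CCC[C@@H]2[C@@]1(C(=O)CCC)OC3=O | intermediate
24 | ring A β-keto ester, drawn as chelated enol | COC(=O)C2=C(O)CC[C@@H]1[C@H]2[C@]23C=CCC[C@@H]2[C@@]1(C(=O)CCC)OC3=O | intermediate
25 | ring A enol triflate (C7a=C3a–OTf) | COC(=O)C2=C(OS(=O)(=O)C(F)(F)F)CC[C@@H]1[C@H]2[C@]23C=CCC[C@@H]2[C@@]1(C(=O)CCC)OC3=O | intermediate
26 | 1-pentyne | CCCC#C | starting material
27 | enyne methyl ester (pent-1-ynyl at C3a, CO2Me at C7a) | COC(=O)C2=C(C#CCCC)CC[C@@H]1[C@H]2[C@]23C=CCC[C@@H]2[C@@]1(C(=O)CCC)OC3=O | intermediate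
28 | enynoic acid | OC(=O)C2=C(C#CCCC)CC[C@@H]1[C@H]2[C@]23C=CCC[C@@H]2[C@@]1(C(=O)CCC)OC3=O | intermediate
29 | CNP0423313.1 | CCC/C=C1\OC(=O)C2=C1CC[C@@H]1[C@H]2[C@]23C=CCC[C@@H]2[C@@]1(C(=O)CCC)OC3=O | target

Total step count: 25. Longest linear sequence: 25 steps (1 → 29); 3 and 26 enter as purchased building blocks.

Steps most likely to fail

Step 16. The acyl transfer may reverse, or the product may be opened, because the liberated methoxide attacks the non-enolisable β-keto lactone; the C6′ enolate may also be diverted (for example onto the ring A ester) faster than it equilibrates. The fallback sets out from 18. Heating with Me3SiCl and Et3N in DMF should give, under equilibrating conditions, the more substituted trimethylsilyl enol ether F1. A catalytic amount of anhydrous tetrabutylammonium difluorotriphenylsilicate in THF then releases the C7a′ enolate regiospecifically. This enolate acylates intramolecularly while the expelled methoxide is consumed by the next molecule of silyl enol ether, so no alkoxide accumulates. The sequence comes back to the route at 19.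

Step 6. The doubly benzylic C–O bond formed by early reduction of the fluorenone carbonyl may be lost by hydrogenolysis, or that carbinol may steer hydrogen delivery to different faces of the two rings. The fallback sets out from 8. The ketone is masked by aprotic ketalisation (1,2-bis(trimethylsilyloxy)ethane, catalytic Me3SiOTf, CH2Cl2; the phenol is recovered on work-up) as the spiro-1,3-dioxolane F2. Hydrogenation over Rh/Al2O3 as in step 6 should then give the all-cis ketal alcohol F3 without a benzylic hydroxyl ever being present. Pyridinium p-toluenesulfonate in wet acetone frees the all-cis hydroxy ketone F4. Dess–Martin oxidation of its single alcohol comes back to the route at 10.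

Step 10. The basic ylide may enolise the hindered ketone instead of adding to it, with epimerisation at C6 or C3a′ or simple recovery of ketone. The fallback sets out from 12. Non-basic Takai–Lombardo methylenation (Zn, CH2Br2, TiCl4, THF) should give the exocyclic methylene compound F5. OsO4/NMO from the convex H-face gives the primary–tertiary diol F6. Selective oxidation of the primary alcohol (TEMPO, PhI(OAc)2) gives the α-hydroxy aldehyde F7. Addition of excess n-PrMgBr in THF at −78 °C comes back to the route at 14, either C8′ epimer being usable.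

Further compounds
F1 | step 16 | trimethylsilyl enol ether of 18 (C7a′=C7′–OSiMe3) | COC(=O)C2=C(OC)CC[C@@H]1[C@H]2C2=C(O[Si](C)(C)C)CCC[C@@H]2[C@@]1([C@@H](OCc3ccc(OC)cc3)CCC)OC(=O)OC
F2 | step 6 | spiro-1,3-dioxolane (C9 ketal) of fluorenone 8 | COC(=O)c1c(O)ccc2c1-c1c(O[Si](C)(C)C(C)(C)C)cccc1C23OCCO3
F3 | step 6 | rac-all-cis ketal alcohol (C3′ dioxolane, C3a–OH, C7′–OTBS; one enantiomer drawn) | COC(=O)[C@H]2[C@@H](O)CC[C@@H]1[C@H]2[C@@H]2[C@H](O[Si](C)(C)C(C)(C)C)CCC[C@@H]2C13OCCO3
F4 | step 6 | rac-all-cis hydroxy ketone (C3′ ketone, C3a–OH, C7′–OTBS; one enantiomer drawn) | COC(=O)[C@H]2[C@@H](O)CC[C@@H]1[C@H]2[C@@H]2[C@H](O[Si](C)(C)C(C)(C)C)CCC[C@@H]2C1=O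
F5 | step 10 | C3′ methylene compound | COC(=O)C2=C(OC)CC[C@@H]1[C@H]2[C@@H]2[C@H](O[Si](C)(C)C(C)(C)C)CCC[C@@H]2C1=C
F6 | step 10 | C3′ hydroxy, C3′ hydroxymethyl diol (tertiary OH on the H-face) | COC(=O)C2=C(OC)CC[C@@H]1[C@H]2[C@@H]2[C@H](O[Si](C)(C)C(C)(C)C)CCC[C@@H]2[C@@]1(CO)O
F7 | step 10 | C3′ hydroxy C3′ carbaldehyde | COC(=O)C2=C(OC)CC[C@@H]1[C@H]2[C@@H]2[C@H](O[Si](C)(C)C(C)(C)C)CCC[C@@H]2[C@@]1(C=O)O
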